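The single product in these flasks is a passing stage: in the green run it read 31% at 50.0 s but 24% at 120 s, so I wanted to know how much of it stands in the tail of the run.

| setting | green | red | south-west | south | north | east |
|---|---|---|---|---|---|---|
| substrate | 0.029 M | 0.35 M | 0.050 M | 0.10 M | 0.20 M | 0.40 M |
| gas | 3.8 mM (held) | 3.8 mM (held) | 3.8 mM (held) | 3.8 mM (held) | 3.8 mM (held) | 3.8 mM (held) |
| remark | run made earlier | run made earlier |  |  |  |  |
| time |  |  | 4.0 min | 4.0 min | 4.0 min | 4.0 min |

- green (time / s: single product / %, substrate / %): 10.0: 16, 88; 15.0: 16, 81; 20.0: 19, 76; 30.0: 21, 69; 50.0: 31, 50; 80.0: 29, 35; 120: 24, 21
- red (time / s: single product / %, substrate / %): 15.0: 16, 83; 30.0: 18, 75; 50.0: 29, 57; 60.0: 30, 48; 80.0: 29, 42; 90.0: 28, 37; 120: 24, 24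

(readings scatter by 2 percentage points)

- the numbers in the tables scatter by 2 percentage points (one standard deviation)
- at the start none of the gas is in solution
- "hardly changes" means that all values lie within two and a half points (for a concentration: within two and a half percent of the largest)

- amount of single product at the end, in percent of the substrate charged for south-west, south, north, east, in this order
- how the row runs (falls all the way / rises, then falls / rises all the way / falls, then rises / hardly changes)

My zero of the scale was a flask in which, at held gas, each step is first order (pseudo-first-order): its percentages do not depend on the charge, and its row is flat. The green and red charges, 0.029 M and 0.35 M, gave substrate readings of 21% and 24% at 120 s, so I read the flasks as close to that zero and took green to stand for south-west and red for east.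

I followed the run in slow motion. In the first instants no gas is in solution, yet the green run's first reading, at 10.0 s, already shows substrate at 88%. In the middle the single product peaks, and there its making equals its loss. The green peak reading has 31% of single product beside 50% of substrate, so in the first-order picture each percent of single product is lost faster than each percent of substrate is used. In the tail a first-order product then follows the substrate at a fixed ratio, product at the peak divided by substrate minus product at the peak, which gave 1.63 for green. The asked time is twice the last reading time, so the first-order remainder there is the square of the last reading, 4.41% for green. The two multiplied give 7.20%, which is what I call the tail share: tail ratio times squared remainder. The same reckoning on red gave a ratio of 1.67, a remainder of 5.76% and a tail share of 9.60%. That is a rise of 2.4 percentage points from the green to the red charge, a reading-based figure with the scatter of 2 points in each input, and I took it as narrowly inside the margin of "hardly changes", which was the shape I chose.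

The forecast gave 7.3%, 7.4%, 7.6% and 7.9%, with the shape hardly changes, and held that “The slight slowing at high charge adds under one point across the row”. My top value stood higher than its top value, but we chose the same shape.

The flask gave 8.36%, 8.63%, 9.21% and 10.5%, and the shape was: hardly changes.

    substrate + coupling partner → single product (k = 3.56 L mol⁻¹ s⁻¹)
    gas ⇌ coupling partner, rate k2*(csat - [coupling partner]) (kL = 5.99 s⁻¹)
    coupling partner + single product ⇌ double product (K = 7960 L mol⁻¹, k = 5.74 L mol⁻¹ s⁻¹)

In south-west, the forward rate alone of the step from coupling partner and single product to double product gave the single product a half-life of 0.53 min at the asked time, shorter than the 4.0 min of the run, and double product stood at 87.5% at the end. The green tail share, 7.20%, lay 1.2 points below south-west. The red tail share, 9.60%, lay 0.9 points below east, where the single product ended at 10.5%.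

All runs come from a simulation with made-up constants; noise was put on by code.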